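**Plan**

1. Retrosynthetic cuts, in order: C11–H (hemiperketal → peroxide); the C8–O–O–C11 bridge, replaced by a direct C8–C11 σ-bond (an 8,11-cyclocembrane: cyclobutan-11-ol fused to a 12-membered carbocycle); C1–C2 plus the lactone C–O (intramolecular 2-(methoxycarbonyl)allylation); C11–C12 (alkenyllithium + cyclobutanone); C8–C9 (semipinacol ring expansion of a 1-alkenylcyclopropanol) and C8–C11 (alkenyllithium + cyclopropanone).
2. Forward: geraniol → C2–C11 cyclobutanone → addition of the C12–C14/C1 alkenyl unit → acrylate C15–C17 → Cr(II) closes the 12-membered ring and the cis-lactone → O2 insertion turns the cyclobutane into the 1,2-dioxane and the 12-ring into the 14-ring → C11 reduction.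
3. Enabling feature: the two peroxide carbons C8 and C11 are 1,4-related through C9–C10 and C8 is fully substituted. A C8–C9–C10–C11 cyclobutan-11-ol therefore fragments only at C8–C11, to a tertiary C8 radical and a C11 ketone, which take up O2 as the O–O bridge.
4. Stereochemistry: C7 by reagent control (Shi epoxidation); C1/C2 cis from the (Z)-allylchromium chair transition state; C8 from O2 capture anti to the 7-acetoxy group on the macrocyclic radical; C11 from exo-face hydride delivery. The cyclobutane centres are sacrificial; 3E comes from geraniol and 12Z from a Z-selective iodo-olefination.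
5. The peroxide is introduced only in the last two steps, so no earlier reagent has to tolerate an O–O bond.

Key step: step 19

Remark: cembrane numbering (C1/C2 = lactone β/γ carbons, C8/C11 = peroxide carbons) is used for all intermediates; the D-fructose-derived Shi ketone is taken to give the R configuration at the CH carbon of a trisubstituted olefin, so its enantiomer is used in step 6.

**Route**

Step 1
Reactants: 1 geraniol
Product: 2 geranyl tert-butyldiphenylsilyl ether
Conditions: TBDPSCl, imidazole, CH2Cl2, 0 °C → rt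
Reagents that add atoms: tert-butyl(chloro)diphenylsilane, CC(C)(C)[Si](Cl)(c1ccccc1)c1ccccc1
Why: Silyl ether formation at the primary allylic alcohol; the bulky TBDPS group survives t-BuLi and periodic acid and later shields the C3=C4 olefin; no stereocentre is formed.

Step 2
Reactants: 2 geranyl TBDPS ether
Product: 3 racemic 6,7-epoxide of 2 (geraniol numbering)
Conditions: mCPBA, NaHCO3, CH2Cl2, −20 → 0 °C
Reagents that add atoms: 3-chloroperbenzoic acid, OOC(=O)c1cccc(Cl)c1
Why: Prilezhaev epoxidation should take the electron-richer distal trisubstituted olefin before the one deactivated by the allylic oxygen; the epoxide configuration is irrelevant because both carbons are cleaved in step 3.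

Step 3
Reactants: 3 racemic epoxide
Product: 4 (4E)-6-(TBDPS-oxy)-4-methylhex-4-enal
Conditions: H5IO6, THF/Et2O, 0 °C
Reagents that add atoms: none
Why: Periodic acid opens the epoxide and cleaves the resulting glycol (Malaprade-type cleavage), releasing acetone and leaving the E-olefin and silyl ether untouched.

Step 4
Reactants: 4 aldehyde
Product: 5 tert-butyl{[(2E,6Z)-7-iodo-3-methylocta-2,6-dien-1-yl]oxy}diphenylsilane
Conditions: EtPPh3I, n-BuLi, THF; I2, −78 °C; NaHMDS; then 4, −78 → −20 °C
Reagents that add atoms: ethyltriphenylphosphonium iodide, CC[P+](c1ccccc1)(c1ccccc1)c1ccccc1.[I-]; iodine, II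
Why: Stork–Zhao-type Wittig iodo-olefination with the unstabilised α-iodo ylide Ph3P=C(I)CH3 should give the (Z)-2-iodoalkene (iodine cis to the chain) under kinetic control.

Step 5
Reactants: 5 vinyl iodide; 6 1-ethoxycyclopropan-1-ol
Product: 9 1-[(2Z,6E)-8-(TBDPS-oxy)-6-methylocta-2,6-dien-2-yl]cyclopropan-1-ol, via alkenyllithium 7 (not isolated), via cyclopropanone 8 (not isolated)
Conditions: 5, t-BuLi (2 equiv), Et2O, −78 °C; 6 pretreated with MeMgBr (1 equiv), THF, −78 → 0 °C; combine, → rt; aq. NH4Cl
Reagents that add atoms: none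
Why: Iodine–lithium exchange with retention of olefin geometry, then 1,2-addition of the alkenyllithium to cyclopropanone released from the hemiketal magnesium salt (cyclopropanone hemiketal method for 1-alkenylcyclopropanols).

Step 6
Reactants: 9 alkenylcyclopropanol
Product: 11 (2R)-2-[(1S,4E)-1-hydroxy-4-methyl-6-(TBDPS-oxy)hex-4-en-1-yl]-2-methylcyclobutan-1-one, via epoxy cyclopropanol 10 (not isolated)
Conditions: L-fructose-derived Shi ketone (30 mol %), Oxone (1.3 equiv), K2CO3, Bu4NHSO4, MeCN/DMM/aq. borate–EDTA buffer, 0 °C; extractive work-up; then BF3·OEt2 (10 mol %), CH2Cl2, −78 °C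
Reagents that add atoms: potassium peroxymonosulfate (Oxone), [K+].[O-]S(=O)(=O)OO
Why: Shi asymmetric epoxidation (chiral dioxirane, spiro transition state) sets C7 as S by reagent control at the cyclopropyl-activated olefin in preference to the hindered allylic-silyloxy olefin, and the Lewis acid then triggers a semipinacol ring expansion in which a cyclopropane C–C bond migrates to C8 anti to the epoxide C–O bond with C7–O retained; the rearrangement is deferred until Oxone is removed so that the cyclobutanone cannot undergo Baeyer–Villiger oxidation.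

Step 7
Reactants: 11 β-hydroxycyclobutanone
Product: 12 TBS ether of 11
Conditions: TBSOTf, 2,6-lutidine, CH2Cl2, −78 °C
Reagents that add atoms: tert-butyldimethylsilyl triflate, CC(C)(C)[Si](C)(C)OS(=O)(=O)C(F)(F)F
Why: Silyl ether formation at the hindered secondary alcohol under non-nucleophilic, weakly basic conditions avoids retro-aldol cleavage; stereocentres are untouched.

Step 8
Reactants: 13 3-[(4-methoxybenzyl)oxy]propan-1-ol
Product: 14 3-[(4-methoxybenzyl)oxy]propanal
Conditions: Dess–Martin periodinane, NaHCO3, CH2Cl2, 0 °C → rt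
Reagents that add atoms: none
Why: Dess–Martin oxidation of a primary alcohol to the aldehyde without over-oxidation.

Step 9
Reactants: 14 aldehyde
Product: 15 1-({[(3Z)-4-iodopent-3-en-1-yl]oxy}methyl)-4-methoxybenzene
Conditions: EtPPh3I, n-BuLi, THF; I2, −78 °C; NaHMDS; then 14, −78 → −20 °C
Reagents that add atoms: ethyltriphenylphosphonium iodide, CC[P+](c1ccccc1)(c1ccccc1)c1ccccc1.[I-]; iodine, II
Why: The same Stork–Zhao-type iodo-olefination fixes the 12Z geometry, with iodine (the future C11 position) cis to C14.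

Step 10
Reactants: 15 vinyl iodide; 12 cyclobutanone
Product: 18 (11S,8R,7S)-configured 11-triethylsilyloxy cyclobutane carrying the (Z)-5-(PMB-oxy)pent-2-en-2-yl group at C11 (see SMILES), via alkenyllithium 16 (not isolated), via lithium cyclobutanolate 17 (not isolated)
Conditions: 15, t-BuLi (2 equiv), Et2O, −78 °C; then 12, −78 °C; then TESOTf, −78 → 0 °C
Reagents that add atoms: triethylsilyl triflate, CC[Si](CC)(CC)OS(=O)(=O)C(F)(F)F
Why: Iodine–lithium exchange (retention) and 1,2-addition to the strained cyclobutanone, expected anti to the bulky C7 side chain; in situ O-silylation prevents later lactol formation with the C1 aldehyde, and the C8/C11 configuration is of no consequence because both centres are erased in step 19.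

Step 11
Reactants: 18 PMB ether
Product: 19 primary alcohol at C1
Conditions: DDQ, CH2Cl2/pH 7 buffer, 0 °C
Reagents that add atoms: none
Why: Oxidative cleavage of the PMB ether via its benzylic oxocarbenium ion; silyl ethers and trisubstituted olefins are inert under buffered conditions.

Step 12
Reactants: 19 alcohol
Product: 20 β,γ-unsaturated aldehyde at C1
Conditions: Dess–Martin periodinane, NaHCO3, CH2Cl2, 0 °C; used crude
Reagents that add atoms: none
Why: Buffered Dess–Martin oxidation gives the (Z)-4-methyl-3-enal without base, so conjugation of the olefin is avoided.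

Step 13
Reactants: 20 aldehyde; 21 methyl propiolate
Product: 23 Morita–Baylis–Hillman-type adduct (methyl 2-(1-hydroxyalkyl)acrylate; C1 epimers), via vinylalane 22 (not isolated)
Conditions: 21, DIBAL-H, NMO, THF, 0 °C; then 20, 0 °C → rt
Reagents that add atoms: none
Why: Hydroalumination of the propiolate gives the α-aluminoacrylate, which adds 1,2 to the aldehyde (vinylalumination) without the amine base of a Baylis–Hillman reaction; the new carbinol centre is unselective and becomes sp2 in step 17.

Step 14
Reactants: 23 tris-silyl ether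
Product: 24 tetraol (C2, C7, C1 and C11 hydroxyls free)
Conditions: TBAF, AcOH, THF, rt → 40 °C
Reagents that add atoms: none
Why: Fluoride-mediated cleavage of the TES, TBS and TBDPS ethers, buffered with acetic acid so that the acrylate is not attacked by alkoxide.

Step 15
Reactants: 24 tetraol
Product: 25 (2E)-enal at C2
Conditions: MnO2, CH2Cl2, rt
Reagents that add atoms: none
Why: MnO2 should oxidise the primary allylic alcohol chemoselectively; the electron-poor MBH carbinol and the non-allylic alcohols react much more slowly.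

Step 16
Reactants: 25 enal triol
Product: 26 1,7-diacetate (tertiary C11 hydroxyl free)
Conditions: Ac2O, pyridine, DMAP (5 mol %), CH2Cl2, 0 °C
Reagents that add atoms: acetic anhydride, CC(=O)OC(C)=O
Why: Acylation of the two secondary alcohols, with the tertiary cyclobutanol too hindered to react; it installs the final 7-acetate and activates the MBH alcohol.

Step 17
Reactants: 26 diacetate
Product: 27 methyl (Z)-2-(bromomethyl)enoate
Conditions: LiBr, THF, rt
Reagents that add atoms: lithium bromide, [Li+].[Br-]
Why: SN2′ displacement of the MBH acetate by bromide gives the thermodynamically favoured (Z)-allylic bromide (ester trans to C14), while the unactivated 7-acetate is untouched.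

Step 18
Reactants: 27 allylic bromide enal
Product: 29 (1S,2S,7S,8R,11S)-7-acetoxy-11-hydroxy-8,11-cyclocembra-3E,12Z,15(17)-trien-16,2-olide, via seco hydroxy ester 28 (not isolated)
Conditions: CrCl2 (6 equiv), THF, slow addition to 2 mM, rt; aq. NH4Cl; PPTS (cat.), CH2Cl2 if lactonisation is incomplete
Reagents that add atoms: none
Why: Intramolecular Nozaki–Hiyama-type Cr(II) 2-(alkoxycarbonyl)allylation followed by lactonisation; the γ-substituted allylchromium from the (Z)-bromide should add through a chair Zimmerman–Traxler transition state to the syn adduct and hence the cis-lactone, with the absolute sense (1S,2S) left to the conformational bias of the bicyclic 12-membered transition state.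

Step 19
Reactants: 29 macrocyclic cyclobutanol
Product: 31 (1S,2S,7S,8R)-7-acetoxy-8,11-epidioxy-11-hydroxycembra-3E,12Z,15(17)-trien-16,2-olide (hemiperketal), via hydroperoxy enone 30 (not isolated)
Conditions: Co(acac)2 (20–30 mol %), O2 (1 atm), MeCN, 25–40 °C
Reagents that add atoms: dioxygen, O=O
Why: Co(II)/O2 converts the only free hydroxyl, the C11 cyclobutanol, into an alkoxy radical whose β-scission breaks the strained C8–C11 ring-fusion bond, giving the 14-membered ring with a C11 enone carbonyl and a tertiary C8 radical that captures O2; the peroxyl radical is reduced to hydroperoxide 30, which adds to the C11 carbonyl. The closest known reaction type is the Co(acac)2/O2 oxidative ring expansion of cyclobutanols to 1,2-dioxan-3-ols (and the Mn-mediated cyclopropanol to 1,2-dioxolan-3-ol analogue). The carbocycle is not closed but enlarged from 12 to 14 members by the fragmentation, and the 1,2-dioxane closes by 6-exo-trig attack of the hydroperoxide oxygen on C11=O. C8 is set in the O2 capture, expected anti to the 7-acetoxy group on a radical held by the macrocycle with C6–C7 and C8–C9 antiperiplanar (7,8-anti = 8R), while the C11 hemiperketal centre is labile and is fixed in step 20; the cyclobutane configurations at C8 and C11 of 29 are erased, so both cyclobutanol epimers converge. The step needs regioselective scission towards C8 and not C10, secured by the fully substituted C8 (tertiary radical), and O2 capture faster than transannular radical addition or hydrogen transfer, secured by the O2 atmosphere, the absence of a silane or alcohol reductant and the electron-poor or remote alkenes.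

Step 20
Reactants: 31 hemiperketal
Product: 32 denticulatolide
Conditions: Et3SiH (5 equiv), BF3·OEt2, CH2Cl2, −78 °C
Reagents that add atoms: none
Why: Lewis-acid ionisation of the hemiperketal to the peroxycarbenium ion and hydride transfer from the silane (ionic hydrogenation); hydride should enter the exo face opposite the ten-carbon bridge that arches from C7 to C12, placing C12 cis to C7 (11S), and the O–O bond, acetate and lactone should survive at −78 °C.

**Compound list**

1 | geraniol, (2E)-3,7-dimethylocta-2,6-dien-1-ol | CC(C)=CCC/C(C)=C/CO | starting material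
2 | tert-butyl{[(2E)-3,7-dimethylocta-2,6-dien-1-yl]oxy}diphenylsilane | CC(C)=CCC/C(C)=C/CO[Si](c1ccccc1)(c1ccccc1)C(C)(C)C | intermediate
3 | rac-tert-butyl{[(2E)-5-(3,3-dimethyloxiran-2-yl)-3-methylpent-2-en-1-yl]oxy}diphenylsilane | CC1(C)OC1CC/C(C)=C/CO[Si](c1ccccc1)(c1ccccc1)C(C)(C)C | intermediate
4 | (4E)-6-[(tert-butyldiphenylsilyl)oxy]-4-methylhex-4-enal | O=CCC/C(C)=C/CO[Si](c1ccccc1)(c1ccccc1)C(C)(C)C | intermediate
5 | tert-butyl{[(2E,6Z)-7-iodo-3-methylocta-2,6-dien-1-yl]oxy}diphenylsilane | C/C(I)=C/CC/C(C)=C/CO[Si](c1ccccc1)(c1ccccc1)C(C)(C)C | intermediate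
6 | 1-ethoxycyclopropan-1-ol (cyclopropanone ethyl hemiketal) | CCOC1(O)CC1 | starting material
7 | [(2E,6E)-8-(TBDPS-oxy)-6-methylocta-2,6-dien-2-yl]lithium | [Li]/C(C)=C\CC/C(C)=C/CO[Si](c1ccccc1)(c1ccccc1)C(C)(C)C | intermediate
8 | cyclopropanone | O=C1CC1 | intermediate
9 | 1-[(2Z,6E)-8-(TBDPS-oxy)-6-methylocta-2,6-dien-2-yl]cyclopropan-1-ol | C/C(=C/CC/C(C)=C/CO[Si](c1ccccc1)(c1ccccc1)C(C)(C)C)C1(O)CC1 | intermediate
10 | 1-[(2S,3S)-2-methyl-3-{(3E)-3-methyl-5-(TBDPS-oxy)pent-3-en-1-yl}oxiran-2-yl]cyclopropan-1-ol | OC1(CC1)[C@@]2(C)O[C@H]2CC/C(C)=C/CO[Si](c3ccccc3)(c3ccccc3)C(C)(C)C | intermediate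
11 | (2R)-2-[(1S,4E)-1-hydroxy-4-methyl-6-(TBDPS-oxy)hex-4-en-1-yl]-2-methylcyclobutan-1-one | O=C1CC[C@]1(C)[C@@H](O)CC/C(C)=C/CO[Si](c1ccccc1)(c1ccccc1)C(C)(C)C | intermediate
12 | (2R)-2-[(1S,4E)-1-(TBS-oxy)-4-methyl-6-(TBDPS-oxy)hex-4-en-1-yl]-2-methylcyclobutan-1-one | O=C1CC[C@]1(C)[C@@H](O[Si](C)(C)C(C)(C)C)CC/C(C)=C/CO[Si](c1ccccc1)(c1ccccc1)C(C)(C)C | intermediate
13 | 3-[(4-methoxybenzyl)oxy]propan-1-ol | OCCCOCc1ccc(OC)cc1 | starting material
14 | 3-[(4-methoxybenzyl)oxy]propanal | O=CCCOCc1ccc(OC)cc1 | intermediate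
15 | 1-({[(3Z)-4-iodopent-3-en-1-yl]oxy}methyl)-4-methoxybenzene | C/C(I)=C/CCOCc1ccc(OC)cc1 | intermediate
16 | [(2E)-5-(PMB-oxy)pent-2-en-2-yl]lithium | [Li]/C(C)=C\CCOCc1ccc(OC)cc1 | intermediate
17 | lithium (1S,2R)-cyclobutan-1-olate from 16 and 12 (alkenyl cis to the C8 methyl) | C/C(=C/CCOCc1ccc(OC)cc1)[C@@]1(O[Li])CC[C@]1(C)[C@@H](O[Si](C)(C)C(C)(C)C)CC/C(C)=C/CO[Si](c1ccccc1)(c1ccccc1)C(C)(C)C | intermediate
18 | (1S,2R)-2-methyl-1-[(2Z)-5-(PMB-oxy)pent-2-en-2-yl]-2-[(1S,4E)-1-(TBS-oxy)-4-methyl-6-(TBDPS-oxy)hex-4-en-1-yl]-1-(triethylsilyloxy)cyclobutane | C/C(=C/CCOCc1ccc(OC)cc1)[C@@]1(O[Si](CC)(CC)CC)CC[C@]1(C)[C@@H](O[Si](C)(C)C(C)(C)C)CC/C(C)=C/CO[Si](c1ccccc1)(c1ccccc1)C(C)(C)C | intermediate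
19 | primary alcohol from 18 (PMB removed; (3Z)-4-cyclobutyl-pent-3-en-1-ol unit) | C/C(=C/CCO)[C@@]1(O[Si](CC)(CC)CC)CC[C@]1(C)[C@@H](O[Si](C)(C)C(C)(C)C)CC/C(C)=C/CO[Si](c1ccccc1)(c1ccccc1)C(C)(C)C | intermediate
20 | (3Z)-pent-3-enal from 19 (C1 aldehyde) | C/C(=C/CC=O)[C@@]1(O[Si](CC)(CC)CC)CC[C@]1(C)[C@@H](O[Si](C)(C)C(C)(C)C)CC/C(C)=C/CO[Si](c1ccccc1)(c1ccccc1)C(C)(C)C | intermediate
21 | methyl propiolate | C#CC(=O)OC | starting material
22 | diisobutyl[1-(methoxycarbonyl)vinyl]alane | C=C(C(=O)OC)[Al](CC(C)C)CC(C)C | intermediate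
23 | methyl 2-methylidene-3-hydroxy ester (MBH adduct of 20; C1 epimers; silyl ethers intact) | C=C(C(=O)OC)C(O)C/C=C(/C)[C@@]1(O[Si](CC)(CC)CC)CC[C@]1(C)[C@@H](O[Si](C)(C)C(C)(C)C)CC/C(C)=C/CO[Si](c1ccccc1)(c1ccccc1)C(C)(C)C | intermediate
24 | tetraol (1-OH, 2-OH, 7-OH, 11-OH) from 23 | C=C(C(=O)OC)C(O)C/C=C(/C)[C@@]1(O)CC[C@]1(C)[C@@H](O)CC/C(C)=C/CO | intermediate
25 | (2E)-enal triol from 24 | C=C(C(=O)OC)C(O)C/C=C(/C)[C@@]1(O)CC[C@]1(C)[C@@H](O)CC/C(C)=C/C=O | intermediate
26 | 1,7-diacetate of 25 | C=C(C(=O)OC)C(OC(C)=O)C/C=C(/C)[C@@]1(O)CC[C@]1(C)[C@@H](OC(C)=O)CC/C(C)=C/C=O | intermediate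
27 | methyl (2Z)-2-(bromomethyl)alk-2-enoate (CH2Br cis to C14) carrying the 7-acetate, C11 cyclobutanol and C2 enal | COC(=O)/C(CBr)=C/C/C=C(/C)[C@@]1(O)CC[C@]1(C)[C@@H](OC(C)=O)CC/C(C)=C/C=O | intermediate
28 | seco hydroxy ester: 12-membered (1S,2S)-2-hydroxy-1-[1-(methoxycarbonyl)vinyl] carbocycle | C=C(C(=O)OC)[C@H]1[C@@H](O)/C=C(\C)CC[C@H](OC(C)=O)[C@@]2(C)CC[C@]2(O)/C(C)=C\C1 | intermediate
29 | (1S,2S,7S,8R,11S)-7-acetoxy-11-hydroxy-8,11-cyclocembra-3E,12Z,15(17)-trien-16,2-olide | C=C1C(=O)O[C@H]2/C=C(\C)CC[C@H](OC(C)=O)[C@@]3(C)CC[C@]3(O)/C(C)=C\C[C@@H]12 | intermediate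
30 | (1S,2S,7S,8R)-7-acetoxy-8-hydroperoxy-11-oxocembra-3E,12Z,15(17)-trien-16,2-olide | C=C1C(=O)O[C@H]2/C=C(\C)CC[C@H](OC(C)=O)[C@](C)(OO)CCC(=O)/C(C)=C\C[C@@H]12 | intermediate
31 | (1S,2S,7S,8R,11S)-7-acetoxy-8,11-epidioxy-11-hydroxycembra-3E,12Z,15(17)-trien-16,2-olide (C11 anomeric centre labile) | C=C1C(=O)O[C@H]2/C=C(\C)CC[C@H](OC(C)=O)[C@@]3(C)CC[C@](O)(OO3)/C(C)=C\C[C@@H]12 | intermediate
32 | denticulatolide, (1S,2S,7S,8R,11S)-7-acetoxy-8,11-epidioxycembra-3E,12Z,15(17)-trien-16,2-olide | C=C1C(=O)O[C@H]2/C=C(\C)CC[C@H](OC(C)=O)[C@@]3(C)CC[C@H](OO3)/C(C)=C\C[C@@H]12 | target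

**Step count**

Total: 20 steps (1–7 C2–C11 fragment, 8–9 C12–C14/C1 fragment, 10–20 after convergence). Longest linear sequence: 18 steps (1–7, then 10–20).

**Steps most likely to fail**

Step 19. The C8 radical is planar, so O2 may be captured on both faces or on the wrong one. The open hydroperoxide 30 may also be decomposed by cobalt before it closes, and transannular radical addition may compete. The fallback forms the C8–O bond by an ionic path with neighbouring-group control. It sets out from 29: silver-catalysed radical ring-opening bromination (NBS, AgNO3 cat., K2S2O8) should give the 14-membered γ-bromo enone F1, whose C8 configuration does not matter. AgOTf with anhydrous H2O2 (urea–H2O2 in ether) then ionises the tertiary bromide. The 7-acetoxy group should capture the cation as the more stable trans-bridged acetoxonium ion, which H2O2 opens at C8 with inversion (Prévost-type anti opening). This gives the 7,8-anti hydroperoxide 30, which closes and rejoins the route at 31.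

Step 20. Hydride may be delivered to the wrong face of the peroxycarbenium ion, the 12Z olefin may isomerise in the allyl-cation-like intermediate, or reduction may occur at C13. The fallback replaces hydride delivery by a reagent-controlled reduction followed by SN2 ring closure. It sets out from 31 through its open form 30: 2-methoxypropene with PPTS masks the hydroperoxide as the peroxyketal enone F2. (S)-Me-CBS with catecholborane should reduce the C11 ketone to the (11R)-allylic alcohol F3. MsCl/Et3N at −40 °C gives the mesylate F4, used crude. Aqueous AcOH/THF unmasks the hydroperoxide, which displaces the mesylate (6-exo-tet, inversion, assisted by Cs2CO3) and arrives directly at 32.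

Step 18. Oligomerisation may outrun closure of the strained 12-membered ring, and facial selectivity relative to the remote C7/C8/C11 centres may be poor. The fallback uses a catalyst-controlled allylboration in place of the chromium Barbier reaction. It sets out from 26: Pd-catalysed borylation of the MBH acetate (B2pin2, Pd2(dba)3, DMSO) should give the (Z)-2-(methoxycarbonyl)allyl pinacol boronate F5. Intramolecular allylboration of the enal under chiral phosphoric acid catalysis at high dilution should proceed through a closed chair transition state to the syn adduct, with the face fixed by the catalyst. Lactonisation then rejoins the route at 29.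

**Further compounds**

F1 | step 19 | (1S,2S,7S)-7-acetoxy-8-bromo-11-oxocembra-3E,12Z,15(17)-trien-16,2-olide (C8 epimers) | C=C1C(=O)O[C@H]2/C=C(\C)CC[C@H](OC(C)=O)C(C)(Br)CCC(=O)/C(C)=C\C[C@@H]12
F2 | step 20 | (1S,2S,7S,8R)-7-acetoxy-8-[(2-methoxypropan-2-yl)peroxy]-11-oxocembra-3E,12Z,15(17)-trien-16,2-olide | C=C1C(=O)O[C@H]2/C=C(\C)CC[C@H](OC(C)=O)[C@](C)(OOC(C)(C)OC)CCC(=O)/C(C)=C\C[C@@H]12
F3 | step 20 | (1S,2S,7S,8R,11R)-7-acetoxy-11-hydroxy-8-[(2-methoxypropan-2-yl)peroxy]cembra-3E,12Z,15(17)-trien-16,2-olide | C=C1C(=O)O[C@H]2/C=C(\C)CC[C@H](OC(C)=O)[C@](C)(OOC(C)(C)OC)CC[C@@H](O)/C(C)=C\C[C@@H]12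
F4 | step 20 | 11-methanesulfonate of F3 | C=C1C(=O)O[C@H]2/C=C(\C)CC[C@H](OC(C)=O)[C@](C)(OOC(C)(C)OC)CC[C@@H](OS(C)(=O)=O)/C(C)=C\C[C@@H]12
F5 | step 18 | methyl (2E)-2-[(pinacolboryl)methyl]alk-2-enoate analogue of 27 (Bpin in place of Br) | COC(=O)/C(CB1OC(C)(C)C(C)(C)O1)=C/C/C=C(/C)[C@@]1(O)CC[C@]1(C)[C@@H](OC(C)=O)CC/C(C)=C/C=O
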